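The numbers in the tables are calculated from invented constants, noise included.

Replace the fall of the solid substrate by its mean slope, and read from that slope when the solid should clear.

| setting | zeta | beta | elm | oak |
|---|---|---|---|---|
| solid substrate | 0.10 M | 0.10 M | 0.10 M | 0.10 M |
| reagent | 4 equiv | 4 equiv | 4.00 equiv | 4.00 equiv |
| scavenger | 1.7 equiv | 3.2 equiv | 1.50 equiv | 2.00 equiv |
| remark | run made earlier | run made earlier |  |  |
| time |  |  | 1.0 h | 1.0 h |

- zeta (time / min: solid substrate / %, single product / %): 2.50: 91.7, 0.8; 5.00: 83.8, 2.6; 8.00: 78.0, 10.4; 15.0: 57.1, 21.3; 30.0: 19.9, 42.4
- beta (time / min: solid substrate / %, single product / %): 2.50: 90.9, 0.1; 5.00: 83.8, 2.0; 8.00: 76.1, 9.7; 15.0: 58.4, 21.2; 30.0: 22.3, 41.4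

(readings scatter by 1 percentage point)

- what is said of released group includes idle adduct
- solid substrate is a solid; its amount is given per volume of the solution
- on the list of suspects stand: starting material + reagent -> single product + released group; starting material + released group <-> idle adduct; reagent + double product -> tris adduct + released group; scavenger + released group -> scavenged by-product; solid substrate <-> starting material; reagent + single product -> double product + released group
- at the start none of the solid substrate is in solution
- what has only dissolved of solid substrate counts as not reacted

1. part of the solid substrate that has reacted (what has only dissolved counts as not reacted) at the end, elm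
2. part of the solid substrate that has reacted (what has only dissolved counts as not reacted) at the end, oak
3. what raising the equivalents of scavenger from its lowest to its highest value here does to the part of the solid substrate that has reacted (what has only dissolved counts as not reacted) (changes below 5 percentage points count as none) (no change / it falls / it rises)

The zeta run, with 1.7 equiv of scavenger, and the beta run, with 3.2 equiv, end at 19.9 % and 22.3 % solid substrate, a gap of 2.4 percentage points against a scatter of 1 point per reading. The two runs can therefore be averaged into the feed rate F, the mean concentration of solid substrate lost per unit time between first and last reading, 0.00255 M min⁻¹. Charge over F gives a clearing time of 39.2 min, shorter than the 1.0 h allowed. This reckoning therefore expects no solid at the end of elm or oak, with the same clearing time in both, but it gives no percentage of its own.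

The forecast says 93 % for elm, 97 % for oak and no change: “The gap is under 5 points”.

The flask gives 95.2 % for elm and 95.1 % for oak; from the lowest to the highest scavenger that counts as no change, a shift of −0.13 points.

    starting material + reagent → single product + released group (k = 0.00490 M⁻¹ s⁻¹)
    starting material + released group ⇌ idle adduct, settled at all times (K = 4.60 M⁻¹)
    reagent + double product → tris adduct + released group (k = 0.00320 M⁻¹ s⁻¹)
    scavenger + released group → scavenged by-product (k = 2.40 M⁻¹ s⁻¹)
    solid substrate ⇌ starting material, rate k5*(cs5 - [starting material]) while solid is left; crystals form when [starting material] > cs5 (solubility = 0.0700 M, k = 8.30 × 10⁻⁴ s⁻¹)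
    reagent + single product → double product + released group (k = 0.00100 M⁻¹ s⁻¹)

Free scavenger ends at 0.0350 % of its charge in elm and 20.3 % in oak, yet idle adduct holds 0.207 % of the solid substrate charged at the end of elm, and its tying up makes no difference that counts. F puts the solid of elm at 23.4 % at 0.500 h, and elm then holds 21.4 %. For the neighbour with 0.25 M of solid substrate, same equivalents and time, F gives a clearing time of 98.0 min, longer than 1.0 h, and that flask ends with 29.6 % solid substrate and 64.8 % reacted.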